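**Retrosynthetic overview**
- Feature used: in ring A the C3 carbinol sits beside the C4 gem-dimethyl carbon. C4 is bonded to C5, the α′-carbon of the ring-B enone (C6=O, C7=C8). The array C3(OH)–C4–C5–C6(=O) is read as an epoxide opened at its tertiary end by an enol ether.
- Disconnections: (a) the C11–OAr ether (umbelliferone, made last); (b) C4–C5, which opens ring A to a ring-B silyl dienol ether carrying a (3R)-3,4-epoxide chain on C10; (c) C6=O, from allylic oxidation.
- (d) C9–C11, from a [2,3] shift out of a C7 carbinol made by reagent-controlled reduction; (e) the epoxide, from reagent-controlled epoxidation at the first enone, where the side-chain alkene is the only electron-rich one.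
- (f) Ring B, from Michael–aldol annulation of melonal and ethyl vinyl ketone (sets C10). Ring order: B first, A last; the coumarin rings are bought.

Key step: step 9

Numbering: drimane numbering is kept for all intermediates (ring A = C1–C5 + C10, ring B = C5–C10, C11 = CH2O on C9, C12 = methyl on C8).

Assumption: the enantiomer of the diamine salt is chosen so that the sense of induction with a dialkyl-branched aldehyde is the one written in step 1.

**Step 1**
Reactants: 1 melonal (2,6-dimethylhept-5-enal, racemic); 2 ethyl vinyl ketone (pent-1-en-3-one)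
Product: 4 (R)-2,4-dimethyl-4-(4-methylpent-3-enyl)cyclohex-2-enone, via keto aldehyde 3 (not isolated)
Conditions: trans-cyclohexane-1,2-diamine (30 mol %, the enantiomer that gives the (R)-enone), trans-cyclohexane-1,2-dicarboxylic acid (30 mol %, the matched enantiomer), CH2Cl2, 0 °C to rt; then piperidine, AcOH (20 mol % each), toluene, 60 °C
Reagents that add atoms: none
Why: Enamine Michael addition of an α-branched aldehyde to a vinyl ketone followed by intramolecular aldol condensation (Robinson-type annulation); racemic 1 converges on the enamine, the chiral primary ammonium salt shields one enamine face and sets C10, and because methyl and homoprenyl differ little the induction should be only moderate, so the residual C10 antipode is turned by the reagent-controlled steps 2 and 3 into a diastereomer of 6 that is removed by chromatography.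

**Step 2**
Reactants: 4 (R)-2,4-dimethyl-4-(4-methylpent-3-enyl)cyclohex-2-enone
Product: 5 (R)-4-{2-[(R)-3,3-dimethyloxiran-2-yl]ethyl}-2,4-dimethylcyclohex-2-enone
Conditions: Shi ketone (1,2:4,5-di-O-isopropylidene-β-D-erythro-2,3-hexodiulo-2,6-pyranose, 30 mol %), KHSO5 (Oxone, 2KHSO5·KHSO4·K2SO4), K2CO3, Bu4NHSO4 (cat), Na2B4O7/Na2(EDTA) buffer pH 10.5, MeCN–CH2(OMe)2–H2O, 0 °C
Reagents that add atoms: potassium peroxymonosulfate, [K+].[O-]S(=O)(=O)OO
Why: Shi asymmetric epoxidation, in which the electrophilic chiral dioxirane attacks only the electron-rich C3=C4 alkene and leaves the enone alkene alone, the spiro transition state of the D-fructose-derived ketone giving the (3R)-epoxide; done at this point, neither the borane of step 3 nor the allylic oxidation of step 7 meets a second alkene.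

**Step 3**
Reactants: 5 (R)-4-{2-[(R)-3,3-dimethyloxiran-2-yl]ethyl}-2,4-dimethylcyclohex-2-enone
Product: 6 (1R,4S)-4-{2-[(R)-3,3-dimethyloxiran-2-yl]ethyl}-2,4-dimethylcyclohex-2-enol (drimane 3R,7R,10S; hydroxyl cis to the C10 methyl)
Conditions: (S)-Me-CBS oxazaborolidine [(S)-1-methyl-3,3-diphenyltetrahydro-1H,3H-pyrrolo[1,2-c][1,3,2]oxazaborole, 20 mol %], catecholborane (1.8 equiv), toluene, −78 °C; then MeOH, H2O
Reagents that add atoms: none
Why: Corey–Bakshi–Shibata reduction, in which the 2-methylalkenyl arm acts as the large group so that the (S)-catalyst delivers hydride to give the (7R)-alcohol independently of the remote centres, while catecholborane at −78 °C spares the epoxide.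

**Step 4**
Reactants: 6 the (3R,7R,10S)-allylic alcohol; 7 tributyl(iodomethyl)stannane
Product: 8 tributylstannylmethyl ether of 6 (3R,7R,10S)
Conditions: KH, THF, 0 °C; then 7, 18-crown-6 (cat), 0 °C to rt
Reagents that add atoms: none
Why: Williamson etherification of the potassium alkoxide with the reactive α-stannyl iodide, which touches no stereocentre and leaves the trisubstituted epoxide alone.

**Step 5**
Reactants: 8 tributylstannylmethyl ether of 6
Product: 10 [(1S,6S)-6-{2-[(R)-3,3-dimethyloxiran-2-yl]ethyl}-2,6-dimethylcyclohex-2-enyl]methanol (drimane 3R,9S,10S; CH2OH cis to the C10 methyl), via lithiomethyl ether 9 (not isolated)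
Conditions: n-BuLi (1.2 equiv), THF, −78 to −30 °C; then H2O
Reagents that add atoms: none
Why: Still–Wittig [2,3]-sigmatropic rearrangement, in which tin–lithium exchange is faster than any attack on the epoxide and the suprafacial shift through the conformer with pseudoaxial O-7 places the CH2O unit on C9 on the face that O-7 occupied, so that C11 is cis to the C10 methyl and the alkene moves to C7=C8.

**Step 6**
Reactants: 10 the (3R,9S,10S)-homoallylic alcohol
Product: 11 tert-butyldimethylsilyl ether of 10
Conditions: TBSCl, imidazole, DMF, rt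
Reagents that add atoms: tert-butyldimethylsilyl chloride, CC(C)(C)[Si](C)(C)Cl
Why: Standard silylation of the only hydroxyl group, giving a C11 ether that tolerates the oxidation, the amide base and the aluminium Lewis acid to come.

**Step 7**
Reactants: 11 tert-butyldimethylsilyl ether of 10
Product: 12 (4S,5R)-4-(tert-butyldimethylsilyloxymethyl)-5-{2-[(R)-3,3-dimethyloxiran-2-yl]ethyl}-3,5-dimethylcyclohex-2-enone (drimane 3R,9S,10R)
Conditions: Rh2(cap)4 (cap = caprolactamate, 1 mol %), t-BuOOH (70 % in water, 5 equiv), K2CO3 (0.5 equiv), CH2Cl2, rt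
Reagents that add atoms: tert-butyl hydroperoxide, CC(C)(C)OO
Why: Allylic C–H oxidation by tert-butylperoxyl radicals, of the kind used on α-ionone-type cyclohexenes; C7=C8 is now the only alkene, C6 is its only allylic methylene, and C9–H is shielded by C10 and the silyloxymethyl group.

**Step 8**
Reactants: 12 the C6 enone
Product: 14 tert-butyl({(1R,6S)-6-{2-[(R)-3,3-dimethyloxiran-2-yl]ethyl}-2,6-dimethyl-4-(trimethylsilyloxy)cyclohexa-2,4-dienyl}methoxy)dimethylsilane (drimane 3R,9R,10S), via lithium dienolate 13 (not isolated)
Conditions: LiN(i-Pr)2 (LDA, 1.15 equiv), THF, −78 °C; Me3SiCl (1.5 equiv), −78 to 0 °C; pentane, cold aq NaHCO3 wash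
Reagents that add atoms: trimethylsilyl chloride, C[Si](C)(C)Cl
Why: Kinetic α′-deprotonation of a β-methyl enone at C5 (the behaviour known for isophorone) and O-silylation give the cross-conjugated 2-silyloxydiene, while C9 and the epoxide are untouched at −78 °C.

**Step 9**
Reactants: 14 the ring-B trimethylsilyl dienol ether with the (3R)-epoxide chain
Product: 16 (3R,5S,9R,10S)-11-(tert-butyldimethylsilyloxy)-3-hydroxydrim-7-en-6-one, via cis-fused C5 epimer 15 (not isolated)
Conditions: MeAlCl2 (1 M in hexanes, 1.5 equiv), CH2Cl2, −78 °C; aq NaHCO3; crude material in K2CO3 (0.3 equiv), MeOH, rt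
Reagents that add atoms: none
Why: MeAlCl2 binds the epoxide oxygen and loosens the C4–O bond at the tertiary carbon, C5 (the terminus of the C5=C6 enol ether) attacks C4 from the side opposite to oxygen, and loss of the silyl group from the oxocarbenium ion returns the C6 ketone conjugated with C7=C8 while C3 keeps its oxygen and its (R) configuration. The closest known reaction type is the Lewis-acid-promoted intramolecular opening of trisubstituted epoxides by silyl enol ethers, as in epoxide-initiated cyclisations that terminate on a silyl enol ether. Ring A (C1–C5, C10) closes 6-endo-tet with respect to the epoxide and exo with respect to the enol double bond. The step needs attack at C4 and not 5-exo attack at C3, which the two methyl groups secure by localising the positive charge on C4, and it needs C5 as the only nucleophilic site, which the kinetic cross-conjugated dienol ether secures. Because C4 must approach C5 perpendicular to the diene plane, the new bond is axial on ring B and the kinetic product should be the cis-fused epimer 15, reached through a boat-like or largely SN1-like transition state, since this (3R)-epoxide cannot hold C3–O anti to the forming bond in an all-chair array. C5, the only new stereocentre, is therefore set under thermodynamic control: K2CO3 in MeOH enolises C5–H (as in the C5 epimerisation of 7-en-6-one steroids), cleaves any C3 silyl ether and should funnel the material to trans-fused 16 with equatorial C3–OH, C9 staying untouched under these mild conditions.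

**Step 10**
Reactants: 16 the C11 silyl ether
Product: 17 (3R,5S,9R,10S)-3,11-dihydroxydrim-7-en-6-one
Conditions: HF·pyridine, pyridine, THF, 0 °C to rt
Reagents that add atoms: none
Why: Fluoride-driven cleavage of the primary silyl ether under non-basic conditions, which avoids γ-deprotonation at C9 and retro-aldol-type loss of C11.

**Step 11**
Reactants: 17 the diol; 18 umbelliferone (7-hydroxycoumarin)
Product: 19 ligupersin A, 7-{[(3R,5S,9R,10S)-3-hydroxy-6-oxodrim-7-en-11-yl]oxy}coumarin
Conditions: PPh3, DIAD, THF, 0 °C to rt
Reagents that add atoms: none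
Why: Mitsunobu etherification, in which only the primary C11–OH forms the oxyphosphonium salt at a useful rate (C3–OH is secondary and flanked by the gem-dimethyl carbon) and the acidic phenol (pKa about 8) displaces it at a carbon that is not stereogenic.

**Compound list**
1 | melonal (2,6-dimethylhept-5-enal, racemic) | CC(C)=CCCC(C)C=O | starting material
2 | ethyl vinyl ketone | CCC(=O)C=C | starting material
3 | (R)-2-methyl-2-(4-methylpent-3-enyl)-5-oxoheptanal | O=C[C@](C)(CCC=C(C)C)CCC(=O)CC | intermediate
4 | (R)-2,4-dimethyl-4-(4-methylpent-3-enyl)cyclohex-2-enone | O=C1CC[C@@](C)(CCC=C(C)C)C=C1C | intermediate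
5 | (R)-4-{2-[(R)-3,3-dimethyloxiran-2-yl]ethyl}-2,4-dimethylcyclohex-2-enone | O=C1CC[C@@](C)(CC[C@H]2OC2(C)C)C=C1C | intermediate
6 | (1R,4S)-4-{2-[(R)-3,3-dimethyloxiran-2-yl]ethyl}-2,4-dimethylcyclohex-2-enol | O[C@@H]1CC[C@@](C)(CC[C@H]2OC2(C)C)C=C1C | intermediate
7 | tributyl(iodomethyl)stannane | CCCC[Sn](CI)(CCCC)CCCC | starting material
8 | tributylstannylmethyl ether of 6 | CCCC[Sn](CCCC)(CCCC)CO[C@@H]1CC[C@@](C)(CC[C@H]2OC2(C)C)C=C1C | intermediate
9 | lithiomethyl ether of 6 | [Li]CO[C@@H]1CC[C@@](C)(CC[C@H]2OC2(C)C)C=C1C | intermediate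
10 | [(1S,6S)-6-{2-[(R)-3,3-dimethyloxiran-2-yl]ethyl}-2,6-dimethylcyclohex-2-enyl]methanol | C1C[C@@](C)(CC[C@H]2OC2(C)C)[C@H](CO)C(C)=C1 | intermediate
11 | tert-butyldimethylsilyl ether of 10 | C1C[C@@](C)(CC[C@H]2OC2(C)C)[C@H](CO[Si](C)(C)C(C)(C)C)C(C)=C1 | intermediate
12 | (4S,5R)-4-(tert-butyldimethylsilyloxymethyl)-5-{2-[(R)-3,3-dimethyloxiran-2-yl]ethyl}-3,5-dimethylcyclohex-2-enone | O=C1C[C@@](C)(CC[C@H]2OC2(C)C)[C@H](CO[Si](C)(C)C(C)(C)C)C(C)=C1 | intermediate
13 | lithium cross-conjugated dienolate of 12 | [Li]OC1=C[C@@](C)(CC[C@H]2OC2(C)C)[C@H](CO[Si](C)(C)C(C)(C)C)C(C)=C1 | intermediate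
14 | trimethylsilyl dienol ether of 12 (key-step precursor) | C[Si](C)(C)OC1=C[C@@](C)(CC[C@H]2OC2(C)C)[C@H](CO[Si](C)(C)C(C)(C)C)C(C)=C1 | intermediate
15 | (3R,5R,9R,10S)-11-(tert-butyldimethylsilyloxy)-3-hydroxydrim-7-en-6-one (cis-fused) | CC1=CC(=O)[C@H]2C(C)(C)[C@H](O)CC[C@@]2(C)[C@@H]1CO[Si](C)(C)C(C)(C)C | intermediate
16 | (3R,5S,9R,10S)-11-(tert-butyldimethylsilyloxy)-3-hydroxydrim-7-en-6-one (key-step product) | CC1=CC(=O)[C@@H]2C(C)(C)[C@H](O)CC[C@@]2(C)[C@@H]1CO[Si](C)(C)C(C)(C)C | intermediate
17 | (3R,5S,9R,10S)-3,11-dihydroxydrim-7-en-6-one | CC1=CC(=O)[C@@H]2C(C)(C)[C@H](O)CC[C@@]2(C)[C@@H]1CO | intermediate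
18 | umbelliferone | O=c1ccc2ccc(O)cc2o1 | starting material
19 | ligupersin A | CC1=CC(=O)[C@@H]2C(C)(C)[C@H](O)CC[C@@]2(C)[C@@H]1COc1ccc2ccc(=O)oc2c1 | target

**Step count**
Total step count: 11. Longest linear sequence: 11 (from 1 to 19).

**Steps most likely to fail**

Step 9.
- What may go wrong: once aluminium is bound, the C4–O bond may ionise. A 1,2-hydride shift from C3 (Meinwald-type rearrangement to the isopropyl ketone), or capture by chloride, may then outrun attack by the hindered C5. The reason is that the (3R)-epoxide paired with this C10 configuration has no all-chair, anti-periplanar array for the axial attack on C5. The C5 equilibration may also be slow.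
- Fallback: C3 is no longer taken from the epoxide but set after ring closure. The fallback sets out from 12.
- Acid hydrolysis (HClO4 cat, THF–H2O, 0 °C; water enters at C4, so C3 is retained) gives the (3R)-diol F1. MsCl in pyridine gives the C3 mesylate F2. K2CO3 in MeOH closes, with inversion, to the (3S)-epoxy enone F3.
- LiN(i-Pr)2 then Me3SiCl gives the (3S)-dienol ether F4. In F4 the C3–O bond can lie anti to the forming bond in a chair.
- MeAlCl2, then K2CO3 in MeOH, should give the trans-fused axial 3-epi alcohol F5. Dess–Martin periodinane gives the 3,6-dione F6.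
- NaBH4 in MeOH–CH2Cl2 at −78 °C reduces the saturated C3 ketone in preference to the hindered enone. Hydride comes from the face opposite to the axial C4 and C10 methyl groups. This gives the equatorial (3R)-alcohol and brings the route back at 16.

Step 1.
- What may go wrong: the two enamine geometries (methyl against homoprenyl) may be discriminated poorly, which would leave little induction at C10.
- Fallback: C10 is obtained by separating diastereomers after two reagent-controlled steps, not by catalyst control. The fallback sets out from 1 and 2.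
- The annulation is run with pyrrolidine and AcOH alone and gives the racemic enone F7.
- Step 2 then gives 5 together with the C10-epimeric epoxy enone F8. Step 3 gives 6 together with the C10-epimeric allylic alcohol F9.
- In 6 the hydroxyl is cis to the ring methyl at C10, and in F9 it is trans. The two are separated by chromatography at the cost of half of the material, and the route is rejoined at 6.

Step 11.
- What may go wrong: displacement at the β-branched C11 may be slow. The oxyphosphonium ion may then collapse by vinylogous elimination (loss of H-9) to a cross-conjugated dienone, or C3–OH may begin to compete.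
- Fallback: the roles are reversed, so that C11–OH is the nucleophile and no leaving group is ever placed on C11. The fallback sets out from 18 and 17.
- Tf2O in pyridine converts 18 into the coumarin-7-yl triflate F10. Miyaura borylation (B2pin2, PdCl2(dppf), KOAc, dioxane, 80 °C) gives the coumarin-7-boronic acid pinacol ester F11. KHF2 in MeOH–H2O gives the potassium coumarin-7-yltrifluoroborate F12.
- Chan–Lam-type oxidative coupling of F12 with the primary hydroxyl of 17 (Cu(OAc)2·H2O 10 mol %, DMAP, 4 Å molecular sieves, O2, CH2Cl2, rt) comes back to the route at 19.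

**Further compounds**
F1 | step 9 | (3R)-3,4-diol from 12 | O=C1C[C@@](C)(CC[C@@H](O)C(C)(C)O)[C@H](CO[Si](C)(C)C(C)(C)C)C(C)=C1
F2 | step 9 | C3 mesylate of F1 | O=C1C[C@@](C)(CC[C@@H](OS(C)(=O)=O)C(C)(C)O)[C@H](CO[Si](C)(C)C(C)(C)C)C(C)=C1
F3 | step 9 | (3S)-epoxy enone, C3 epimer of 12 | O=C1C[C@@](C)(CC[C@@H]2OC2(C)C)[C@H](CO[Si](C)(C)C(C)(C)C)C(C)=C1
F4 | step 9 | (3S)-trimethylsilyl dienol ether, C3 epimer of 14 | C[Si](C)(C)OC1=C[C@@](C)(CC[C@@H]2OC2(C)C)[C@H](CO[Si](C)(C)C(C)(C)C)C(C)=C1
F5 | step 9 | (3S,5S,9R,10S)-11-(tert-butyldimethylsilyloxy)-3-hydroxydrim-7-en-6-one | CC1=CC(=O)[C@@H]2C(C)(C)[C@@H](O)CC[C@@]2(C)[C@@H]1CO[Si](C)(C)C(C)(C)C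
F6 | step 9 | 11-(tert-butyldimethylsilyloxy)drim-7-ene-3,6-dione | CC1=CC(=O)[C@@H]2C(C)(C)C(=O)CC[C@@]2(C)[C@@H]1CO[Si](C)(C)C(C)(C)C
F7 | step 1 | racemic 2,4-dimethyl-4-(4-methylpent-3-enyl)cyclohex-2-enone | O=C1CCC(C)(CCC=C(C)C)C=C1C
F8 | step 1 | C10 epimer of 5 | O=C1CC[C@](C)(CC[C@H]2OC2(C)C)C=C1C
F9 | step 1 | C10 epimer of 6 | O[C@@H]1CC[C@](C)(CC[C@H]2OC2(C)C)C=C1C
F10 | step 11 | 2-oxo-2H-chromen-7-yl trifluoromethanesulfonate | O=S(=O)(Oc1ccc2ccc(=O)oc2c1)C(F)(F)F
F11 | step 11 | 7-(4,4,5,5-tetramethyl-1,3,2-dioxaborolan-2-yl)coumarin | CC1(C)OB(OC1(C)C)c1ccc2ccc(=O)oc2c1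
F12 | step 11 | potassium (2-oxo-2H-chromen-7-yl)trifluoroborate | [K+].F[B-](F)(F)c1ccc2ccc(=O)oc2c1
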